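## Retrosynthetic overview

1. Target 27 comes from bicyclic diol 22 by redox and acyl changes only: MnO2 then Luche reduction at C15 tells the allylic C15–OH apart from C1–OH (acetylated), and the C6 acetal is opened last.
2. Ring D: C13–C16 bond by stannyl-radical 5-exo cyclisation of the C8 propargylic carbinol onto C12=C13 (20 → 22).
3. Rings B and C in one operation: hydroxy aldehyde 11 + alkynoyl-ketene precursor 14 + butadiene give the O20–C7 ester, the C8=C9 Knoevenagel lactone, then the C8–C14/C9–C11 Diels–Alder bonds (18).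
4. Ring A carrier 11: from 4,4-dimethylcyclohexadienone 2; C5 by rhodium-catalysed desymmetrising vinyl addition, quaternary C10 by two α'-alkylations (C20 first, then C9 anti to C6).
5. Ring order: A (purchased) → B + C together → D.

Assumption: labels C1–C20 are ent-kaurane position labels (C7 lactone carbonyl, C20 lactone CH2O, C6 aldehyde carbon, C15 carbinol, C16=C17 methylene); the sense of induction in step 2 is assigned by analogy with the (R)-BINAP/cyclohexenone model, and the ligand antipode is used if it proves opposite.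

## Route

Step 1
Reactants: 1 4,4-dimethylcyclohex-2-en-1-one
Product: 2 4,4-dimethylcyclohexa-2,5-dien-1-one
Conditions: DDQ (1.3 equiv), 1,4-dioxane, reflux
Reagents that add atoms: none
Why: DDQ dehydrogenation of a γ,γ-disubstituted cyclohexenone (hydride abstraction from the enol, then proton loss) gives the achiral cross-conjugated dienone, so no stereocentre is involved.

Step 2
Reactants: 2 4,4-dimethylcyclohexa-2,5-dien-1-one; 3 potassium vinyltrifluoroborate
Product: 4 (5R)-4,4-dimethyl-5-vinylcyclohex-2-en-1-one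
Conditions: [Rh(cod)2]BF4 (3 mol %), (R)-BINAP (3.3 mol %), PhMe/H2O 4:1, 100 °C
Reagents that add atoms: potassium vinyltrifluoroborate (3), C=C[B-](F)(F)F.[K+]
Why: Hayashi–Miyaura rhodium-catalysed asymmetric 1,4-addition desymmetrises the two homotopic enone halves of 2, the (R)-BINAP vinylrhodium species choosing one β-carbon face to set C5, and the dienone is more electrophilic than the product enone so addition stops after one vinyl transfer.

Step 3
Reactants: 4 (5R)-4,4-dimethyl-5-vinylcyclohex-2-en-1-one; 5 benzyl chloromethyl ether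
Product: 6 (5S,6R)-6-[(benzyloxy)methyl]-4,4-dimethyl-5-vinylcyclohex-2-en-1-one (trans)
Conditions: LiN(i-Pr)2, THF, −78 °C; then 5, −78 → −40 °C
Reagents that add atoms: benzyl chloromethyl ether (5), ClCOCc1ccccc1
Why: α'-Deprotonation is the only enolisation open to this enone (C4 is quaternary), and C-alkylation of the cross-conjugated lithium dienolate installs C20 trans to the vinyl group, a centre that is re-enolised in step 5.

Step 4
Reactants: 6 (5S,6R)-6-[(benzyloxy)methyl]-4,4-dimethyl-5-vinylcyclohex-2-en-1-one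
Product: 8 (5S,6R)-6-[(benzyloxy)methyl]-5-(dimethoxymethyl)-4,4-dimethylcyclohex-2-en-1-one, via keto aldehyde 7 (not isolated)
Conditions: O3, CH2Cl2/MeOH 4:1, −78 °C; Me2S, −78 → 0 °C; then HC(OMe)3, TsOH·H2O (5 mol %), 0 °C
Reagents that add atoms: ozone, [O-][O+]=O (carbonyl oxygen of 7); trimethyl orthoformate, COC(OC)OC (both methoxy groups of 8)
Why: Ozonolysis cleaves the electron-rich terminal vinyl group much faster than the electron-poor enone alkene, and immediate cold acetalisation masks the C6 aldehyde before C5 or C10 can epimerise.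

Step 5
Reactants: 8 (5S,6R)-6-[(benzyloxy)methyl]-5-(dimethoxymethyl)-4,4-dimethylcyclohex-2-en-1-one; 9 2,2,2-trifluoroethyl formate
Product: 10 (1S,6R)-1-[(benzyloxy)methyl]-6-(dimethoxymethyl)-5,5-dimethyl-2-oxocyclohex-3-ene-1-carbaldehyde
Conditions: LiN(i-Pr)2, THF, −78 °C; then 9, −78 °C; AcOH quench at −78 °C
Reagents that add atoms: 2,2,2-trifluoroethyl formate (9), O=COCC(F)(F)F
Why: Claisen-type C-formylation of the kinetic α'-lithium enolate with an activated formate sets quaternary C10, the electrophile entering anti to the pseudoaxial dimethoxymethyl group on C5 so that the formyl carbon (C9) is trans and the benzyloxymethyl carbon (C20) cis to C6.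

Step 6
Reactants: 10 (1S,6R)-1-[(benzyloxy)methyl]-6-(dimethoxymethyl)-5,5-dimethyl-2-oxocyclohex-3-ene-1-carbaldehyde
Product: 11 (1S,2R)-2-(dimethoxymethyl)-1-(hydroxymethyl)-3,3-dimethyl-6-oxocyclohexane-1-carbaldehyde
Conditions: H2 (1 atm), Pd/C (10 wt %), EtOAc, 23 °C
Reagents that add atoms: none
Why: Heterogeneous hydrogenation saturates the enone C=C and hydrogenolyses the benzyl ether in one operation, while the neopentyl aldehyde, the ketone and the acetal are untouched and no stereocentre changes.

Step 7
Reactants: 12 3-(trimethylsilyl)propiolic acid; 13 Meldrum's acid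
Product: 14 5-[1-hydroxy-3-(trimethylsilyl)prop-2-yn-1-ylidene]-2,2-dimethyl-1,3-dioxane-4,6-dione
Conditions: DCC, DMAP, CH2Cl2, 0 → 23 °C
Reagents that add atoms: 3-(trimethylsilyl)propiolic acid (12), C[Si](C)(C)C#CC(=O)O
Why: Carbodiimide-mediated C-acylation of Meldrum's acid (Oikawa–Yonemitsu acylation) gives the enolised acyl Meldrum's acid, a storable acylketene precursor with no stereocentre.

Step 8
Reactants: 11 (1S,2R)-2-(dimethoxymethyl)-1-(hydroxymethyl)-3,3-dimethyl-6-oxocyclohexane-1-carbaldehyde; 14 acyl Meldrum's acid; 15 buta-1,3-diene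
Product: 18 cyclohexene-fused spirolactone (7,20-lactone; C1 ketone; C6 dimethyl acetal; C12=C13; C8 carries the 3-(trimethylsilyl)propynoyl group; C5 C8 C9 C10 configured as in 27), via keto ester 16 (not isolated), via alkylidene lactone 17 (not isolated)
Conditions: 14 (1.1 equiv), PhMe, 85 °C; then ZnCl2 (1.5 equiv), 2,6-lutidine (0.2 equiv), 4 Å MS, 23 °C; then 15 (10 equiv), sealed tube, 23 → 40 °C
Reagents that add atoms: acyl Meldrum's acid (14), CC1(C)OC(=O)C(=C(O)C#C[Si](C)(C)C)C(=O)O1; buta-1,3-diene (15), C=CC=C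
Why: Proposed new method: thermolysis of 14 gives an alkynoyl ketene that acylates the primary C20 alcohol, the zinc-chelated β-keto ester then condenses with the non-enolisable C9 aldehyde (intramolecular Knoevenagel) to close lactone ring B, and the resulting doubly activated C8=C9 alkylidene, held as a bidentate ZnCl2 chelate, adds butadiene suprafacially from the face of the flat C1 carbonyl, away from C5 with its dimethoxymethyl group and the neighbouring gem-dimethyl, setting C8 and C9 and closing ring C; the closest known reactions are the Tietze domino Knoevenagel/Diels–Alder sequence and ZnCl2-promoted Diels–Alder reactions of 2-acylcycloalkenones.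

Step 9
Reactants: 18 cyclohexene-fused spirolactone
Product: 20 diol alkyne (1S-OH equatorial and cis to C20; C15 propargylic carbinol as an epimer mixture; terminal alkyne), via silyl alkyne diol 19 (not isolated)
Conditions: NaBH4, CeCl3·7H2O, MeOH, −40 °C; then Bu4NF, AcOH, THF, 0 °C
Reagents that add atoms: none
Why: Luche-type 1,2-reduction reduces the ynone and the C1 ketone, hydride arriving axially at C1 opposite the axial C20 to give the equatorial alcohol, and buffered fluoride then removes the alkynyl silane without basic conditions that could open or shift the lactone; both C15 epimers converge at 23.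

Step 10
Reactants: 20 diol alkyne
Product: 22 bicyclo[3.2.1]octane diol (C16=C17 methylene; C13 as in 27; C15 carbinol as an epimer mixture), via vinylstannane 21 (not isolated)
Conditions: Bu3SnH (1.5 equiv), AIBN (0.2 equiv), PhH (0.02 M), 80 °C; then TsOH·H2O (1.2 equiv), MeOH, 0 °C
Reagents that add atoms: tributyltin hydride, CCCC[SnH](CCCC)CCCC (tin of intermediate 21 only)
Why: Stork-type stannyl radical addition to the terminal alkyne gives a σ-vinyl radical at C16 that closes 5-exo-trig on C13 from the only face the axial C8 side chain can reach (fixing C13), the C12 radical is reduced by Bu3SnH, and protodestannylation in methanol reveals the methylene while the dimethyl acetal is preserved.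

Step 11
Reactants: 22 bicyclo[3.2.1]octane diol
Product: 23 hydroxy enone (C15 ketone conjugated to C16=C17; free 1-OH)
Conditions: MnO2 (20 equiv), CH2Cl2, 23 °C
Reagents that add atoms: none
Why: MnO2 oxidises only the allylic C15 alcohol (both epimers), leaving the saturated C1 alcohol, which erases the C15 mixture and differentiates the two hydroxyls.

Step 12
Reactants: 23 hydroxy enone; 24 acetic anhydride
Product: 25 acetoxy enone (1-OAc; C15 ketone)
Conditions: 24, pyridine, DMAP (cat.), CH2Cl2, 0 → 23 °C
Reagents that add atoms: acetic anhydride (24), CC(=O)OC(C)=O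
Why: Standard DMAP-catalysed acetylation of the only hydroxyl present, with retention at C1.

Step 13
Reactants: 25 acetoxy enone
Product: 26 acetoxy allylic alcohol acetal (15R-OH; otherwise as 27 with C6 as the dimethyl acetal)
Conditions: NaBH4, CeCl3·7H2O, MeOH, −40 °C
Reagents that add atoms: none
Why: Luche 1,2-reduction of the methylene cyclopentanone takes hydride from the exo face (the C14 side), away from the C9–C11–C12 bridge, giving the endo 15R alcohol while the acetate, lactone and acetal survive.

Step 14
Reactants: 26 acetoxy allylic alcohol acetal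
Product: 27 target CNP0117386.1
Conditions: AcOH/THF/H2O 3:1:1, 40 °C
Reagents that add atoms: water, O
Why: Mild acid-catalysed acetal hydrolysis releases the C6 aldehyde without ionising the allylic alcohol or cleaving the acetate, and C5 keeps its configuration because C10 is quaternary and enolisation of the hindered aldehyde is slow.

## Compound list

1 | 4,4-dimethylcyclohex-2-en-1-one | CC1(C)CCC(=O)C=C1 | starting material
2 | 4,4-dimethylcyclohexa-2,5-dien-1-one | CC1(C)C=CC(=O)C=C1 | intermediate
3 | potassium vinyltrifluoroborate | C=C[B-](F)(F)F.[K+] | starting material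
4 | (5R)-4,4-dimethyl-5-vinylcyclohex-2-en-1-one | O=C1C=CC(C)(C)[C@@H](C=C)C1 | intermediate
5 | benzyl chloromethyl ether | ClCOCc1ccccc1 | starting material
6 | (5S,6R)-6-[(benzyloxy)methyl]-4,4-dimethyl-5-vinylcyclohex-2-en-1-one | O=C1C=CC(C)(C)[C@@H](C=C)[C@@H]1COCc1ccccc1 | intermediate
7 | (1S,6R)-6-[(benzyloxy)methyl]-2,2-dimethyl-5-oxocyclohex-3-ene-1-carbaldehyde | O=C1C=CC(C)(C)[C@@H](C=O)[C@@H]1COCc1ccccc1 | intermediate
8 | (5S,6R)-6-[(benzyloxy)methyl]-5-(dimethoxymethyl)-4,4-dimethylcyclohex-2-en-1-one | O=C1C=CC(C)(C)[C@@H](C(OC)OC)[C@@H]1COCc1ccccc1 | intermediate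
9 | 2,2,2-trifluoroethyl formate | O=COCC(F)(F)F | starting material
10 | (1S,6R)-1-[(benzyloxy)methyl]-6-(dimethoxymethyl)-5,5-dimethyl-2-oxocyclohex-3-ene-1-carbaldehyde | c1ccccc1COC[C@@]1(C=O)C(=O)C=CC(C)(C)[C@H]1C(OC)OC | intermediate
11 | (1S,2R)-2-(dimethoxymethyl)-1-(hydroxymethyl)-3,3-dimethyl-6-oxocyclohexane-1-carbaldehyde | OC[C@@]1(C=O)C(=O)CCC(C)(C)[C@H]1C(OC)OC | intermediate
12 | 3-(trimethylsilyl)propiolic acid | C[Si](C)(C)C#CC(=O)O | starting material
13 | Meldrum's acid (2,2-dimethyl-1,3-dioxane-4,6-dione) | CC1(C)OC(=O)CC(=O)O1 | starting material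
14 | 5-[1-hydroxy-3-(trimethylsilyl)prop-2-yn-1-ylidene]-2,2-dimethyl-1,3-dioxane-4,6-dione | CC1(C)OC(=O)C(=C(O)C#C[Si](C)(C)C)C(=O)O1 | intermediate
15 | buta-1,3-diene | C=CC=C | starting material
16 | keto ester: 3-oxo-5-(trimethylsilyl)pent-4-ynoate of 11 at O20 | C[Si](C)(C)C#CC(=O)CC(=O)OC[C@@]1(C=O)C(=O)CCC(C)(C)[C@H]1C(OC)OC | intermediate
17 | alkylidene lactone: 7-(dimethoxymethyl)-8,8-dimethyl-4-[3-(trimethylsilyl)propynoyl]-2-oxaspiro[5.5]undec-4-ene-3,11-dione, spiro centre and C7 as in 11 | C[Si](C)(C)C#CC(=O)C1=C[C@]2(COC1=O)C(=O)CCC(C)(C)[C@H]2C(OC)OC | intermediate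
18 | cyclohexene-fused spirolactone (ring C cis-fused to the lactone, C11 and C14 on the lactone face that carries C1) | C1=CC[C@@H]2[C@](C1)(C(=O)OC[C@]23C(=O)CCC(C)(C)[C@H]3C(OC)OC)C(=O)C#C[Si](C)(C)C | intermediate
19 | silyl alkyne diol (1S-OH; C15 epimers) | C1=CC[C@@H]2[C@](C1)(C(=O)OC[C@]23[C@@H](O)CCC(C)(C)[C@H]3C(OC)OC)C(O)C#C[Si](C)(C)C | intermediate
20 | diol alkyne (1S-OH; C15 epimers) | C1=CC[C@@H]2[C@](C1)(C(=O)OC[C@]23[C@@H](O)CCC(C)(C)[C@H]3C(OC)OC)C(O)C#C | intermediate
21 | vinylstannane (C17 tributylstannyl, E/Z mixture; C15 epimers) | CCCC[Sn](CCCC)(CCCC)C=C1[C@@H]2CC[C@@H]3[C@](C2)(C(=O)OC[C@]32[C@@H](O)CCC(C)(C)[C@H]2C(OC)OC)C1O | intermediate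
22 | bicyclo[3.2.1]octane diol (C15 epimers) | C=C1[C@@H]2CC[C@@H]3[C@](C2)(C(=O)OC[C@]32[C@@H](O)CCC(C)(C)[C@H]2C(OC)OC)C1O | intermediate
23 | hydroxy enone | C=C1[C@@H]2CC[C@@H]3[C@](C2)(C(=O)OC[C@]32[C@@H](O)CCC(C)(C)[C@H]2C(OC)OC)C1=O | intermediate
24 | acetic anhydride | CC(=O)OC(C)=O | starting material
25 | acetoxy enone | C=C1[C@@H]2CC[C@@H]3[C@](C2)(C(=O)OC[C@]32[C@@H](OC(C)=O)CCC(C)(C)[C@H]2C(OC)OC)C1=O | intermediate
26 | acetoxy allylic alcohol acetal | C=C1[C@@H]2CC[C@@H]3[C@](C2)(C(=O)OC[C@]32[C@@H](OC(C)=O)CCC(C)(C)[C@H]2C(OC)OC)[C@@H]1O | intermediate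
27 | CNP0117386.1 | C=C1[C@@H]2CC[C@@H]3[C@](C2)(C(=O)OC[C@]32[C@@H](OC(C)=O)CCC(C)(C)[C@H]2C=O)[C@@H]1O | target

## Count and risks

Total steps: 14. Longest linear sequence: 13 (steps 1–6 and 8–14; step 7 is a one-step side branch).

Most likely to fail:

Step 8. The silyl ynone may compete as a dienophile or may not survive the Knoevenagel stage, and the facial preference at C9 rests on sterics alone. Fallback, setting out from 11 and returning at 18: Knoevenagel condensation of 11 with Meldrum's acid 13 (ethylenediammonium diacetate, CH2Cl2) followed by spontaneous intramolecular alcoholysis gives spirolactone acid F1. ZnCl2-promoted Diels–Alder reaction of this alkyne-free dienophile with 15 gives cycloadduct acid F2. (COCl)2 with catalytic DMF gives acid chloride F3, and acyl Stille coupling with tributyl[(trimethylsilyl)ethynyl]stannane under Pd(PPh3)4 installs the ynone after ring C is in place, giving 18.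

Step 5. C-Formylation to a quaternary α-formyl ketone may stall through O-formylation, or the β-benzyloxy enolate may eliminate. Fallback, setting out from 8 and returning at 10: the same lithium enolate is trapped at −78 °C with gaseous formaldehyde (irreversible aldol, same facial preference) to give hydroxymethyl ketone F4. Dess–Martin oxidation of the new primary alcohol then gives 10.

Step 2. Vinyl transfer to a β-carbon next to a quaternary centre may be slow or poorly selective. Fallback, setting out from 2 and returning at 8: Michael addition of nitromethane to 2 under a 9-amino-9-deoxy-epi-cinchona primary amine with benzoic acid (iminium catalysis) gives nitro enone F5. A Nef reaction run in acidic methanol (NaOMe, then H2SO4/MeOH, −40 °C) converts it directly into acetal enone F6. α'-Alkylation with 5 under the conditions of step 3 gives 8, so that 4, 6 and 7 are bypassed.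

## Further compounds

F1 | step 8 | spirolactone acid: 7-(dimethoxymethyl)-8,8-dimethyl-3,11-dioxo-2-oxaspiro[5.5]undec-4-ene-4-carboxylic acid, stereocentres as in 17 | OC(=O)C1=C[C@]2(COC1=O)C(=O)CCC(C)(C)[C@H]2C(OC)OC
F2 | step 8 | cycloadduct acid: 18 with CO2H on C8 in place of the silylpropynoyl group | C1=CC[C@@H]2[C@](C1)(C(=O)OC[C@]23C(=O)CCC(C)(C)[C@H]3C(OC)OC)C(=O)O
F3 | step 8 | acid chloride of F2 | C1=CC[C@@H]2[C@](C1)(C(=O)OC[C@]23C(=O)CCC(C)(C)[C@H]3C(OC)OC)C(=O)Cl
F4 | step 5 | hydroxymethyl ketone: 6-[(benzyloxy)methyl]-5-(dimethoxymethyl)-6-(hydroxymethyl)-4,4-dimethylcyclohex-2-en-1-one, hydroxymethyl trans to the dimethoxymethyl group | c1ccccc1COC[C@@]1(CO)C(=O)C=CC(C)(C)[C@H]1C(OC)OC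
F5 | step 2 | (5S)-4,4-dimethyl-5-(nitromethyl)cyclohex-2-en-1-one | O=C1C=CC(C)(C)[C@@H](C[N+](=O)[O-])C1
F6 | step 2 | (5S)-5-(dimethoxymethyl)-4,4-dimethylcyclohex-2-en-1-one | O=C1C=CC(C)(C)[C@@H](C(OC)OC)C1
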